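Ring C of the flavanone is traced back to the flat flavone and taken apart at three bonds. The feature exploited is that C4 is a lone carbonyl carbon between C4a of ring A and the C3–C2 pair carrying ring B, while O1 bridges C8a and C2. One palladium-catalysed operation therefore joins an ortho-iodophenol, carbon monoxide and an arylacetylene. It makes C4a–C4, C4–C3 and O1–C2 and closes ring C. The iodophenol already bears both methoxy groups and the C8 prenyl chain; the alkyne carries ring B with its phenol silylated. C2 is then set by ligand-controlled copper hydride reduction, and buffered fluoride frees the phenol.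

Key step: step 7

Assumption: the (S)-antipode of the bisphosphine is taken to give (2S), by analogy with β-substituted cyclic enones. Both antipodes are commercial, so a pilot run (chiral HPLC, CD) fixes the choice.

Numbering: flavonoid numbering (O1, C2–C8a, primes for ring B) is used from the key step on; phenol numbering (C1 = C–O) is used for the ring A building blocks.

Step 1
Reactants: 1 3,5-dimethoxyphenol
Product: 2 1,3-dimethoxy-5-(methoxymethoxy)benzene
Conditions: MOMCl, i-Pr2NEt, CH2Cl2, 0 °C → rt
Reagents that add atoms: chloromethyl methyl ether (MOMCl), COCCl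
Why: O-alkylation of a phenol with an α-chloro ether (MOM protection) is routine, and the acetal is chosen because it out-directs the two methoxy groups in the following lithiations and leaves under mild acid.

Step 2
Reactants: 2 1,3-dimethoxy-5-(methoxymethoxy)benzene; 3 prenyl bromide (1-bromo-3-methylbut-2-ene)
Product: 5 1,5-dimethoxy-3-(methoxymethoxy)-2-(3-methylbut-2-enyl)benzene, via aryllithium 4 (not isolated)
Conditions: n-BuLi, TMEDA, THF, 0 °C; CuI (10 mol %), then 3, −78 °C → rt
Reagents that add atoms: none
Why: Directed ortho-metalation followed by copper-catalysed allylic substitution: the chelating OMOM group and its flanking OMe make the two equivalent C–H bonds beside the acetal kinetically preferred over the one between the methoxy groups, and the aryl nucleophile attacks the unhindered primary carbon of 3 (SN2, not SN2′) to give the linear prenyl chain.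

Step 3
Reactants: 5 1,5-dimethoxy-3-(methoxymethoxy)-2-(3-methylbut-2-enyl)benzene
Product: 7 2-iodo-1,5-dimethoxy-3-(methoxymethoxy)-4-(3-methylbut-2-enyl)benzene, via aryllithium 6 (not isolated)
Conditions: n-BuLi, THF, −20 → 0 °C; I2, THF, −78 °C
Reagents that add atoms: iodine, II
Why: A second directed ortho-metalation with iodine quench: C6–H is the only remaining C–H beside OMOM and the prenyl chain turns the acetal arm towards it, so trapping the carbanion fixes the iodine position and avoids electrophilic iodination of a free ortho-prenylphenol, which would risk iodoetherification of the alkene and attack at C4.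

Step 4
Reactants: 7 2-iodo-1,5-dimethoxy-3-(methoxymethoxy)-4-(3-methylbut-2-enyl)benzene
Product: 8 2-iodo-3,5-dimethoxy-6-(3-methylbut-2-enyl)phenol
Conditions: HCl (0.5 M in MeOH), 40 °C
Reagents that add atoms: none
Why: Acid-catalysed acetal exchange (MOM cleavage) is fast for this twisted, doubly ortho-flanked aryl acetal, so dilute acid and gentle warming suffice, below the acidity needed to cyclise the ortho-prenylphenol to a 2,2-dimethylchroman or to protodeiodinate the ring.

Step 5
Reactants: 9 isovanillin (3-hydroxy-4-methoxybenzaldehyde)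
Product: 10 5-ethynyl-2-methoxyphenol
Conditions: dimethyl (1-diazo-2-oxopropyl)phosphonate, K2CO3 (3 equiv), MeOH, rt; aq. NH4Cl
Reagents that add atoms: dimethyl (1-diazo-2-oxopropyl)phosphonate, COP(=O)(OC)C(=[N+]=[N-])C(C)=O
Why: The Ohira–Bestmann variant of the Seyferth–Gilbert homologation turns ArCHO into ArC≡CH in one operation; it is run before silylation because an aryl silyl ether would not survive K2CO3 in MeOH, and the phenoxide, being meta to the formyl group, does not deactivate it.

Step 6
Reactants: 10 5-ethynyl-2-methoxyphenol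
Product: 11 tert-butyl(5-ethynyl-2-methoxyphenoxy)dimethylsilane
Conditions: TBSCl, imidazole, CH2Cl2, rt
Reagents that add atoms: tert-butyldimethylsilyl chloride (TBSCl), CC(C)(C)[Si](C)(C)Cl
Why: Imidazole-promoted O-silylation of a phenol is reliable and leaves the terminal alkyne untouched, and the silyl ether keeps the ring B oxygen from being acylated in the carbonylation.

Step 7
Reactants: 8 2-iodo-3,5-dimethoxy-6-(3-methylbut-2-enyl)phenol; 11 tert-butyl(5-ethynyl-2-methoxyphenoxy)dimethylsilane; 12 carbon monoxide
Product: 15 2-[3-(tert-butyldimethylsilyloxy)-4-methoxyphenyl]-5,7-dimethoxy-8-(3-methylbut-2-enyl)chromen-4-one, via ynone 13 (not isolated), via enaminone 14 (not isolated)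
Conditions: PdCl2(PPh3)2 (5 mol %), CO (10 bar), Et2NH, 80 °C, autoclave, no copper salt
Reagents that add atoms: none
Why: This is a carbonylative Sonogashira coupling with amine-mediated cyclisation, the established palladium route from 2-iodophenols, CO and terminal alkynes to flavones: the C–I bond of 8 adds oxidatively to zerovalent palladium formed from PdCl2(PPh3)2, CO inserts into the aryl–palladium bond (C4a–C4), and the amine-deprotonated alkyne 11 replaces iodide so that reductive elimination (C4–C3) releases ynone 13. Et2NH then adds in conjugate fashion to 13 to give the push–pull enaminone 14. Ring C closes when the C8a hydroxyl attacks C2 of 14 and expels Et2NH (O1–C2), an addition–elimination that is 6-endo-trig on 14 and amounts overall to a 6-endo-dig closure of 13. No stereocentre is created. Two selectivities are needed: CO insertion ahead of alkynylation (otherwise a 2-arylbenzofuran results), secured by CO pressure and the absence of a copper co-catalyst, and six- over five-membered closure (flavone, not aurone), secured because the amine in 14 has already marked C2 as the only electrophilic carbon. In the substrate, iodine sits meta to the prenyl chain so no Heck-type closure is within reach, the trisubstituted alkene binds palladium poorly, and the masked ring B phenol cannot intercept the aroylpalladium species as an ester.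

Step 8
Reactants: 15 2-[3-(tert-butyldimethylsilyloxy)-4-methoxyphenyl]-5,7-dimethoxy-8-(3-methylbut-2-enyl)chromen-4-one
Product: 16 (2S)-2-[3-(tert-butyldimethylsilyloxy)-4-methoxyphenyl]-5,7-dimethoxy-8-(3-methylbut-2-enyl)chroman-4-one
Conditions: Cu(OAc)2·H2O (5 mol %), (S)-DTBM-SEGPHOS (5.5 mol %), (EtO)2MeSiH, t-BuOH, toluene, 0 °C → rt
Reagents that add atoms: none
Why: Copper hydride catalysed asymmetric conjugate reduction, a reaction type established for β,β-disubstituted cyclic enones and 2-substituted chromen-4-ones: ligated CuH formed from Cu(OAc)2 and the silane delivers hydride to the Re face of prochiral C2 (O1 > C1′ > C3) under control of the chiral bisphosphine, which sets (2S); t-BuOH protonates the copper enolate at once so that β-elimination of the O1 phenoxide gains no time; and the isolated prenyl alkene, the aryl silyl ether and the deactivated 2,4,6-trioxygenated aryl ketone should stay unreduced.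

Step 9
Reactants: 16 (2S)-2-[3-(tert-butyldimethylsilyloxy)-4-methoxyphenyl]-5,7-dimethoxy-8-(3-methylbut-2-enyl)chroman-4-one
Product: 17 (2S)-2-(3-hydroxy-4-methoxyphenyl)-5,7-dimethoxy-8-(3-methylbut-2-enyl)chroman-4-one (CNP0403319.1)
Conditions: TBAF/AcOH (1:1), THF, 0 °C
Reagents that add atoms: none
Why: Fluoride-induced cleavage of the aryl silyl ether is fast at 0 °C, and the acetic acid buffer keeps the medium non-basic, so the retro-oxa-Michael opening to the chalcone, the only pathway that could scramble C2, is shut off; this step is kept apart from step 8 because fluoride plus residual silane would reduce the ketone.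

Compound list
1 | 3,5-dimethoxyphenol | COc1cc(O)cc(OC)c1 | starting material
2 | 1,3-dimethoxy-5-(methoxymethoxy)benzene | COCOc1cc(OC)cc(OC)c1 | intermediate
3 | prenyl bromide (1-bromo-3-methylbut-2-ene) | CC(C)=CCBr | starting material
4 | [2,4-dimethoxy-6-(methoxymethoxy)phenyl]lithium | [Li]c1c(OC)cc(OC)cc1OCOC | intermediate
5 | 1,5-dimethoxy-3-(methoxymethoxy)-2-(3-methylbut-2-enyl)benzene | COCOc1cc(OC)cc(OC)c1CC=C(C)C | intermediate
6 | [2,4-dimethoxy-6-(methoxymethoxy)-5-(3-methylbut-2-enyl)phenyl]lithium | [Li]c1c(OC)cc(OC)c(CC=C(C)C)c1OCOC | intermediate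
7 | 2-iodo-1,5-dimethoxy-3-(methoxymethoxy)-4-(3-methylbut-2-enyl)benzene | COCOc1c(I)c(OC)cc(OC)c1CC=C(C)C | intermediate
8 | 2-iodo-3,5-dimethoxy-6-(3-methylbut-2-enyl)phenol | COc1cc(OC)c(I)c(O)c1CC=C(C)C | intermediate
9 | isovanillin (3-hydroxy-4-methoxybenzaldehyde) | COc1ccc(C=O)cc1O | starting material
10 | 5-ethynyl-2-methoxyphenol | C#Cc1ccc(OC)c(O)c1 | intermediate
11 | tert-butyl(5-ethynyl-2-methoxyphenoxy)dimethylsilane | C#Cc1ccc(OC)c(O[Si](C)(C)C(C)(C)C)c1 | intermediate
12 | carbon monoxide | [C-]#[O+] | starting material
13 | 3-[3-(tert-butyldimethylsilyloxy)-4-methoxyphenyl]-1-[2-hydroxy-4,6-dimethoxy-3-(3-methylbut-2-enyl)phenyl]prop-2-yn-1-one | COc1ccc(C#CC(=O)c2c(OC)cc(OC)c(CC=C(C)C)c2O)cc1O[Si](C)(C)C(C)(C)C | intermediate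
14 | 3-(diethylamino)-3-[3-(tert-butyldimethylsilyloxy)-4-methoxyphenyl]-1-[2-hydroxy-4,6-dimethoxy-3-(3-methylbut-2-enyl)phenyl]prop-2-en-1-one (equilibrating push–pull alkene, geometry not defined) | CCN(CC)C(=CC(=O)c1c(OC)cc(OC)c(CC=C(C)C)c1O)c1ccc(OC)c(O[Si](C)(C)C(C)(C)C)c1 | intermediate
15 | 2-[3-(tert-butyldimethylsilyloxy)-4-methoxyphenyl]-5,7-dimethoxy-8-(3-methylbut-2-enyl)chromen-4-one | COc1ccc(-c2cc(=O)c3c(OC)cc(OC)c(CC=C(C)C)c3o2)cc1O[Si](C)(C)C(C)(C)C | intermediate
16 | (2S)-2-[3-(tert-butyldimethylsilyloxy)-4-methoxyphenyl]-5,7-dimethoxy-8-(3-methylbut-2-enyl)chroman-4-one | COc1ccc([C@@H]2CC(=O)c3c(OC)cc(OC)c(CC=C(C)C)c3O2)cc1O[Si](C)(C)C(C)(C)C | intermediate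
17 | (2S)-2-(3-hydroxy-4-methoxyphenyl)-5,7-dimethoxy-8-(3-methylbut-2-enyl)chroman-4-one | COc1ccc([C@@H]2CC(=O)c3c(OC)cc(OC)c(CC=C(C)C)c3O2)cc1O | target

Total step count: 9. Longest linear sequence: 7 (steps 1–4, then 7–9); steps 5 and 6 form the convergent ring B branch.

Steps most likely to fail

Step 7.
- **What may go wrong:** Oxidative addition and CO insertion at the electron-rich, doubly ortho-flanked iodide may be slow. The amine could then capture the aroylpalladium species, alkynylation could occur without CO, or the silyl ether could erode in hot amine.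
- **Fallback:** It sets out from 5 and 11, returns at 15, and makes the same three bonds one after another without palladium.
- Alkyne 11 is deprotonated (n-BuLi, THF, −78 °C) and acylated with N-methoxy-N-methylcarbamoyl chloride. This gives the Weinreb amide 3-[3-(tert-butyldimethylsilyloxy)-4-methoxyphenyl]-N-methoxy-N-methylprop-2-ynamide F1.
- Aryllithium 6, generated from 5 as in step 3, is added to F1 at −78 °C with a cold acidic quench. This gives the protected ynone 3-[3-(tert-butyldimethylsilyloxy)-4-methoxyphenyl]-1-[4,6-dimethoxy-2-(methoxymethoxy)-3-(3-methylbut-2-enyl)phenyl]prop-2-yn-1-one F2.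
- Et2NH in EtOH at rt adds to F2 to give the protected enaminone 3-(diethylamino)-3-[3-(tert-butyldimethylsilyloxy)-4-methoxyphenyl]-1-[4,6-dimethoxy-2-(methoxymethoxy)-3-(3-methylbut-2-enyl)phenyl]prop-2-en-1-one F3.
- Dilute HCl in MeOH removes the acetal from F3, and the freed phenol displaces the amine to give flavone 15. Steps 3 and 4 are then not needed.

Step 8.
- **What may go wrong:** Turnover may be sluggish with the bulky chiral ligand on this electron-rich vinylogous ester. Facial selectivity may be poor, or the enolate may ring-open.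
- **Fallback:** It sets out from 15, returns at 16, and separates reduction from stereocontrol.
- Flavone 15 is reduced with a small achiral ligand (Cu(OAc)2·H2O, 1,2-bis(diphenylphosphino)benzene, PMHS, t-BuOH, toluene). This gives racemic 2-[3-(tert-butyldimethylsilyloxy)-4-methoxyphenyl]-5,7-dimethoxy-8-(3-methylbut-2-enyl)chroman-4-one F4.
- F4 is resolved kinetically by Noyori-type asymmetric transfer hydrogenation, which does not touch the prenyl alkene (RhCl(Cp*)[(R,R)-TsDPEN], HCO2H/Et3N, EtOAc, rt, stopped near half conversion).
- The (2R)-ketone is expected to be the matched substrate. It should go to (2R,4R)-2-[3-(tert-butyldimethylsilyloxy)-4-methoxyphenyl]-5,7-dimethoxy-8-(3-methylbut-2-enyl)chroman-4-ol F5.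
- The (2S)-ketone stays behind and is separated by chromatography as 16. At most half of the material can be carried on.

Step 3.
- **What may go wrong:** Metalation may go astray, through deprotonation of the benzylic–allylic CH2 of the prenyl chain or of C4–H between the two methoxy groups.
- **Fallback:** It sets out from 1, returns at 8, and replaces steps 1–4 by the same number of operations. Iodine is placed first, and the prenyl group arrives by a sigmatropic shift that can end only at the free ortho carbon.
- NIS in CH2Cl2 at 0 °C attacks the less crowded C2 to give 2-iodo-3,5-dimethoxyphenol F6.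
- O-alkylation with 3-chloro-3-methylbut-1-yne (CuCl2·2H2O cat., DBU, MeCN, 0 °C) gives 2-iodo-1,5-dimethoxy-3-(2-methylbut-3-yn-2-yloxy)benzene F7.
- Semihydrogenation (Pd/CaCO3 poisoned with Pb(OAc)2, quinoline, H2, 1 atm) gives 2-iodo-1,5-dimethoxy-3-(2-methylbut-3-en-2-yloxy)benzene F8.
- Aromatic Claisen rearrangement (N,N-diethylaniline, about 130 °C) transfers the allyl unit with inversion to C6. This delivers the linear prenyl chain and the free hydroxyl of 8 in one event.

Further compounds
F1 | step 7 | 3-[3-(tert-butyldimethylsilyloxy)-4-methoxyphenyl]-N-methoxy-N-methylprop-2-ynamide | CON(C)C(=O)C#Cc1ccc(OC)c(O[Si](C)(C)C(C)(C)C)c1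
F2 | step 7 | 3-[3-(tert-butyldimethylsilyloxy)-4-methoxyphenyl]-1-[4,6-dimethoxy-2-(methoxymethoxy)-3-(3-methylbut-2-enyl)phenyl]prop-2-yn-1-one | COCOc1c(CC=C(C)C)c(OC)cc(OC)c1C(=O)C#Cc1ccc(OC)c(O[Si](C)(C)C(C)(C)C)c1
F3 | step 7 | 3-(diethylamino)-3-[3-(tert-butyldimethylsilyloxy)-4-methoxyphenyl]-1-[4,6-dimethoxy-2-(methoxymethoxy)-3-(3-methylbut-2-enyl)phenyl]prop-2-en-1-one | CCN(CC)C(=CC(=O)c1c(OC)cc(OC)c(CC=C(C)C)c1OCOC)c1ccc(OC)c(O[Si](C)(C)C(C)(C)C)c1
F4 | step 8 | racemic 2-[3-(tert-butyldimethylsilyloxy)-4-methoxyphenyl]-5,7-dimethoxy-8-(3-methylbut-2-enyl)chroman-4-one | COc1ccc(C2CC(=O)c3c(OC)cc(OC)c(CC=C(C)C)c3O2)cc1O[Si](C)(C)C(C)(C)C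
F5 | step 8 | (2R,4R)-2-[3-(tert-butyldimethylsilyloxy)-4-methoxyphenyl]-5,7-dimethoxy-8-(3-methylbut-2-enyl)chroman-4-ol | COc1ccc([C@H]2C[C@@H](O)c3c(OC)cc(OC)c(CC=C(C)C)c3O2)cc1O[Si](C)(C)C(C)(C)C
F6 | step 3 | 2-iodo-3,5-dimethoxyphenol | COc1cc(O)c(I)c(OC)c1
F7 | step 3 | 2-iodo-1,5-dimethoxy-3-(2-methylbut-3-yn-2-yloxy)benzene | C#CC(C)(C)Oc1cc(OC)cc(OC)c1I
F8 | step 3 | 2-iodo-1,5-dimethoxy-3-(2-methylbut-3-en-2-yloxy)benzene | C=CC(C)(C)Oc1cc(OC)cc(OC)c1I
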